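The readings are simulated for an exercise, noise included.

Eta carries less reagent than south but runs longer than south's last reading, so you ask whether the hours make up for the smaller charge.

| setting | south | south-west | theta | zeta | eta |
|---|---|---|---|---|---|
| starting material | 0.10 M | 0.10 M | 0.10 M | 0.10 M | 0.10 M |
| reagent | 0.16 M | 0.54 M | 0.400 M | 0.150 M | 0.120 M |
| remark | run made earlier | run made earlier |  |  |  |
| time |  |  | 30 h | 30 h | 30 h |

| run | time / h | tris adduct / % | starting material / % |
|---|---|---|---|
| south | 1.50 | 0 | 94 |
| south | 3.00 | 1 | 89 |
| south | 5.00 | 2 | 82 |
| south | 8.00 | 1 | 78 |
| south | 12.0 | 2 | 69 |
| south | 20.0 | 5 | 54 |
| south-west | 4.00 | 4 | 62 |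
| south-west | 8.00 | 11 | 36 |
| south-west | 10.0 | 20 | 30 |
| south-west | 15.0 | 30 | 20 |
| south-west | 20.0 | 36 | 13 |

(readings scatter by 1.5 percentage points)

- which of these holds the largest part of the starting material at the end of theta (first product / tetra adduct / bis adduct / tris adduct / starting material)
- which of these holds the largest part of the starting material at the end of zeta (first product / tetra adduct / bis adduct / tris adduct / starting material)
- which of these holds the largest part of the starting material at the end of eta (first product / tetra adduct / bis adduct / tris adduct / starting material)
- tris adduct at the end of eta, in percent of the starting material charged

- percentages count the starting material that a species holds: one idle adduct counts as two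
- tris adduct is meant together with its idle adduct
- steps that have been proposed: starting material + reagent -> first product + by-product; starting material + tris adduct <-> idle adduct; reagent + bis adduct -> tris adduct + by-product; reagent + first product -> bis adduct + by-product; reagent + tris adduct -> tetra adduct + by-product
- in an amount of tris adduct, one idle adduct counts as one tris adduct

Each addition step takes reagent, while the parking of tris adduct on starting material as idle adduct takes none. So call reagent exposure the reagent charge times the hours times the mean fraction of that charge still present; at one starting charge, if the parking keeps pace, these competitive consecutive steps should give one mix per exposure. The first south-west reading gives a first-step constant of 0.221 L mol⁻¹ h⁻¹. The half-exposure, 188 M·min, is then the reagent exposure that leaves half the starting material.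

Now turn the question round: for a rival to lead in eta, starting material must first fall below half. Eta's charge times hours is 216 M·min, above the half-exposure. But losing half the starting material costs at least one reagent each, leaving at most 58.3 % of the reagent. Replacing the curve by its straight-line mean gives 171 M·min, short of the half-exposure.

So I expect starting material to lead eta, with about 53.2 % left. South's last reading is close to that at 54 %, and it shows tris adduct at 5 %, which is my figure. Zeta's exposure at half, 225 M·min, passes the half-exposure, so the test is silent there; I still name starting material. Theta's charge times hours, 720 M·min, and south-west's last, 648 M·min, are not exposures, so I only take theta to end near that last reading, where tris adduct read 36 % against 13 % of starting material. That reading puts tris adduct ahead of starting material, but 51.0 % is unread and could be bis adduct, so naming tris adduct for theta is my judgement, not a result of the test.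

The forecast reasons that “Reagent is used up along the chain”. With a constant of 0.24 and an eta exposure of 2.35 M·h, against my straight-line figure 171 M·min, it names tris adduct, starting material and starting material for theta, zeta and eta, and tris adduct 4 % (2 % to 7 %).

The flasks give tris adduct, starting material and starting material, and eta holds tris adduct 4.56 %.

    starting material + reagent → first product + by-product (k = 0.230 L mol⁻¹ h⁻¹)
    starting material + tris adduct ⇌ idle adduct, settled at all times (K = 12.0 L mol⁻¹)
    reagent + bis adduct → tris adduct + by-product (k = 0.240 L mol⁻¹ h⁻¹)
    reagent + first product → bis adduct + by-product (k = 0.740 L mol⁻¹ h⁻¹)
    reagent + tris adduct → tetra adduct + by-product (k = 0.120 L mol⁻¹ h⁻¹)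

Eta's reagent ends at 41 % of its charge, so its straight-line exposure is 152 M·min, under the half-exposure. That reckons 57.1 % of starting material against the flask's 55.9 %. The neighbour with 0.20 M of reagent ends at 41.0 % of its charge, so its exposure is 254 M·min, past the half-exposure. That reckons 39.2 % against the flask's 37.2 %. South-west read tris adduct 11 % at 36 % of starting material, and the neighbour holds 12.9 %.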